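The runs come from a simulation from invented constants, noise included.

**A false start.** It is tempting to read the quick early fall of starting material as conversion. In the spring run at 1.50 min, however, it had dropped to 56.3% while target stood at 3.3%.

| setting | spring | dawn | flask |
|---|---|---|---|
| starting material | 14 mM (fed, over 12 s) | 54 mM (fed, over 12 s) | 27 mM (fed, over 12 s) |
| protic impurity | 8.1 mM | 8.1 mM | 8.10 mM |
| enzyme | 0.02 mol% | 0.02 mol% | 0.02 mol% |
| added ligand | 11 µM | 11 µM | 11 µM |
| remark | run made earlier | run made earlier |  |
| time |  |  | 40 min |

| run | time / min | target / % | starting material / % |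
|---|---|---|---|
| spring | 1.50 | 3.3 | 56.3 |
| spring | 4.00 | 4.3 | 40.6 |
| spring | 8.00 | 5.2 | 35.0 |
| spring | 15.0 | 5.8 | 32.6 |
| spring | 30.0 | 4.6 | 27.8 |
| dawn | 1.50 | 19.4 | 60.8 |
| dawn | 4.00 | 30.4 | 32.7 |
| dawn | 8.00 | 21.4 | 16.3 |
| dawn | 15.0 | 7.3 | 10.5 |
| dawn | 30.0 | 1.0 | 5.3 |

(scatter of a reading: 0.5 percentage points)

* the best time, 40 min at the latest, for target
* the amount of target, in percent of the starting material charged, at that time



**First instants.** The feed of 12 s was shorter than the wait for the first reading, so I counted the charge as in at once. In this flask the protic impurity was charged at less than the starting material, so I took it as the limiting reagent of a one-to-one loss. That gave 30.0% as the toll, the share of the charge the impurity takes, c(protic impurity)/c(starting material). For spring the toll left 42.1%, and starting material plus target read 40.2% at 8.00 min.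

**The middle.** I expected the enzyme to work on what the toll left. The loading is per starting material, so dawn also held more enzyme than spring, and the two runs differ in both. Spring's highest target reading was 5.8% at 15.0 min. The dawn run, left by the toll with 85.0%, read 30.4% at 4.00 min.

**The end.** Target did not last: in dawn it read 1.0% at 30.0 min, with 5.3% of starting material still there. So I looked for a peak, not an end point. By the toll this flask was to keep 70.0%, which on a straight line put it 65.0% of the way from spring to dawn. My reckoning was therefore 21.8% at 7.85 min.

**The forecast.** It gave 15% (from 9% to 23%) at 7 min, lower than my figure, and it started from the remark “The flask has twice spring's catalyst”.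

**The result.** The flask reached 20.4% at 6.80 min, under this scheme:

    enzyme + target → enzyme + over-reaction product (k = 470 L mol⁻¹ s⁻¹)
    enzyme + added ligand ⇌ idle complex (K = 30000 L mol⁻¹, k = 740 L mol⁻¹ s⁻¹)
    starting material + enzyme → target + enzyme, rate k3*[starting material]^2.5*[enzyme]/(1 + ([starting material]/Kh3)^2.5) (22.0 mM, k = 2.90 × 10⁵ L²·⁵ mol⁻²·⁵ s⁻¹)
    starting material + protic impurity → quenched substrate (k = 1.40 L mol⁻¹ s⁻¹)

At that time quenched substrate stood at 30.0%, the share the toll of 30.0% had named, and protic impurity was down to 0.0370% of its charge. With 2.0 mM of protic impurity in the same flask, the toll fell to 7.41%, quenched substrate stood at 7.41% at 40.0 min, and the best target was 30.0%.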